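**Plan**
- Retrosynthesis: the pyran (O1, C2, C3, C4, C11, C10) is opened at O1–C10 and re-closed through the C3 oxygen to its five-membered isomer, a dihydrofuran carrying the tertiary carbinol. The dihydrofuran is cut at O–C3 and C11–C4 into dibenzoxepinone 8 and epoxyneryl iodide 11. Ketone 8 is cut at the prenyl C–C bond, the C9a–C10 acyl bond and the diaryl ether C–O bond.
- Forward order: diaryl ether (Ullmann), seven-membered oxepinone (Friedel–Crafts), bromination, demethylation, prenylation, silylation, five-membered dihydrofuran (alkylation and 5-exo epoxide opening), six-membered pyran (ring expansion), desilylation.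
- Enabling feature: O1–C10=C11 is an enol ether, so C10 is a masked ketone flanked by the C3/C2 diol. The C10–O bond can therefore pass from the C3 oxygen (ring O, C10, C11, C4, C3) to the C2 oxygen (six-membered ring) by ketal exchange.
- Stereochemistry: both centres come from Sharpless epoxidation of nerol with D-(−)-diisopropyl tartrate. The quaternary C2 is never touched, C3 is inverted once in the epoxide opening, and the ring expansion breaks no bond at either centre.

Key step: step 10

Remark: the (2S,3S) descriptors place the 3-hydroxyl trans to the 2-methyl group, the pattern of anti opening of a (Z)-derived epoxide, so nerol (not geraniol) is the chain source; (2-bromo-4-methoxyphenyl)acetic acid is taken as commercially available.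

**Step 1**
Reactants: 1 (2-bromo-4-methoxyphenyl)acetic acid; 2 3-methoxyphenol
Product: 3 [4-methoxy-2-(3-methoxyphenoxy)phenyl]acetic acid
Conditions: CuI (10 mol%), N,N-dimethylglycine hydrochloride (30 mol%), Cs2CO3 (3 equiv), 1,4-dioxane, 100 °C; then aq HCl
Reagents that add atoms: none
Why: Ullmann diaryl ether coupling of a 2-bromophenylacetic acid with a phenol under copper/amino acid catalysis, the standard entry to 2-aryloxyphenylacetic acids for dibenzoxepinones.

**Step 2**
Reactants: 3 [4-methoxy-2-(3-methoxyphenoxy)phenyl]acetic acid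
Product: 4 3,7-dimethoxydibenzo[b,f]oxepin-10(11H)-one
Conditions: (CF3CO)2O (2.5 equiv), BF3·OEt2 (cat.), CH2Cl2, 0 °C to rt
Reagents that add atoms: none
Why: intramolecular Friedel–Crafts acylation through the mixed anhydride should close the seven-membered ring at the position of the resorcinol-type ring that is ortho to the ether oxygen and para to the methoxy group.

**Step 3**
Reactants: 4 3,7-dimethoxydibenzo[b,f]oxepin-10(11H)-one
Product: 5 2-bromo-3,7-dimethoxydibenzo[b,f]oxepin-10(11H)-one
Conditions: NBS (1.0 equiv), MeCN, 0 °C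
Reagents that add atoms: N-bromosuccinimide O=C1CCC(=O)N1Br
Why: electrophilic aromatic bromination should go to C2, which is ortho to the 3-methoxy group and para to the ether oxygen on the ring that carries no acyl group; the other ring is deactivated by the ketone and C4 is flanked by two oxygens.

**Step 4**
Reactants: 5 2-bromo-3,7-dimethoxydibenzo[b,f]oxepin-10(11H)-one
Product: 6 2-bromo-3,7-dihydroxydibenzo[b,f]oxepin-10(11H)-one
Conditions: BBr3 (4 equiv), CH2Cl2, −78 °C to rt; then H2O
Reagents that add atoms: none
Why: boron tribromide cleavage of aryl methyl ethers, done before any acid-sensitive alkene is present; diaryl ether, ketone and aryl bromide are inert.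

**Step 5**
Reactants: 6 2-bromo-3,7-dihydroxydibenzo[b,f]oxepin-10(11H)-one
Product: 7 3,7-dihydroxy-2-(3-methylbut-2-en-1-yl)dibenzo[b,f]oxepin-10(11H)-one
Conditions: PdCl2(dppf) (5 mol%), K3PO4 (5 equiv), 1,4-dioxane/H2O (5:1), 80 °C
Reagents that add atoms: 3-methylbut-2-enylboronic acid pinacol ester CC(C)=CCB1OC(C)(C)C(C)(C)O1
Why: Suzuki–Miyaura coupling of an aryl bromide with prenyl pinacol boronate should give the linear prenyl arene; under the basic conditions the ketone is shielded from allylboration as the para-phenoxide.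

**Step 6**
Reactants: 7 3,7-dihydroxy-2-(3-methylbut-2-en-1-yl)dibenzo[b,f]oxepin-10(11H)-one
Product: 8 2-(3-methylbut-2-en-1-yl)-3,7-bis(triisopropylsilyloxy)dibenzo[b,f]oxepin-10(11H)-one
Conditions: TIPSCl (2.5 equiv), imidazole (5 equiv), DMF, rt to 40 °C
Reagents that add atoms: chlorotriisopropylsilane CC(C)[Si](Cl)(C(C)C)C(C)C
Why: silylation of both phenols gives ethers that should survive amide bases and weak acid and fall to fluoride at the end.

**Step 7**
Reactants: 9 nerol
Product: 10 [(2R,3S)-3-methyl-3-(4-methylpent-3-en-1-yl)oxiran-2-yl]methanol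
Conditions: Ti(OiPr)4 (10 mol%), D-(−)-diisopropyl tartrate (12 mol%), t-BuOOH (anhydrous, decane), 4 Å MS, CH2Cl2, −20 °C
Reagents that add atoms: tert-butyl hydroperoxide CC(C)(C)OO
Why: Sharpless asymmetric epoxidation; the allylic hydroxyl confines reaction to the 2,3-alkene and the D-(−)-tartrate ligand controls the face, setting the quaternary centre (S, the later pyran C2) and the CH centre (R, inverted in step 9).

**Step 8**
Reactants: 10 [(2R,3S)-3-methyl-3-(4-methylpent-3-en-1-yl)oxiran-2-yl]methanol
Product: 11 (2S,3S)-3-(iodomethyl)-2-methyl-2-(4-methylpent-3-en-1-yl)oxirane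
Conditions: PPh3 (1.3 equiv), imidazole (1.5 equiv), I2 (1.25 equiv), CH2Cl2, 0 °C, dark
Reagents that add atoms: iodine II
Why: Appel-type (Garegg–Samuelsson) conversion of a primary alcohol into the iodide; the epoxide and both stereocentres are untouched (the descriptor at the CH carbon changes only through the priority of CH2I).

**Step 9**
Reactants: 8 2-(3-methylbut-2-en-1-yl)-3,7-bis(triisopropylsilyloxy)dibenzo[b,f]oxepin-10(11H)-one; 11 (2S,3S)-3-(iodomethyl)-2-methyl-2-(4-methylpent-3-en-1-yl)oxirane
Product: 13 (2S)-2-[(2S)-2-hydroxy-6-methylhept-5-en-2-yl]-2,3-dihydrofuran fused at C10–C11 of the bis-silylated 2-prenyldibenzo[b,f]oxepine (ring oxygen on C10), via epoxy ketone 12 (not isolated)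
Conditions: KN(SiMe3)2 (1.05 equiv), THF, −78 °C; 11, −78 to 0 °C; then KN(SiMe3)2 (0.3 equiv), 18-crown-6 (0.3 equiv), 0 to 40 °C; aq NH4Cl
Reagents that add atoms: none
Why: the potassium enolate of the α-aryl ketone should be alkylated on carbon at the CH2–I group (SN2, epoxide intact); the enolate oxygen of 12 then opens the epoxide 5-exo-tet at its less substituted carbon (dihydrofuran annulation of the interrupted Feist–Benary type), which inverts that carbon (R to S) and leaves the quaternary centre alone. Attack through carbon would give a cyclopropane with no strain gain at the cost of a stabilised enolate, so oxygen attack should win under equilibrating conditions.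

**Step 10**
Reactants: 13 dihydrofuran carbinol
Product: 15 (2S,3S)-3-hydroxy-2-methyl-2-(4-methylpent-3-en-1-yl)-3,4-dihydro-2H-pyran fused at C10–C11 of the bis-silylated 2-prenyldibenzo[b,f]oxepine (O1 on C10), via bicyclic ketal 14 (not isolated)
Conditions: PPTS (10 mol%), 4 Å MS, ClCH2CH2Cl, 50 °C; Et3N quench
Reagents that add atoms: none
Why: Proposed new method: protonation of the enol ether at C11 gives the C10 oxocarbenium ion (stabilised by the ring oxygen and the para-silyloxyaryl ring B), the tertiary hydroxyl adds to C10 to give the 2,7-dioxabicyclo[2.2.1]heptane ketal 14, and cleavage of the other C10–O bond with loss of H-11 gives the six-membered enol ether, so the C10–O bond passes from the secondary to the tertiary oxygen. The closest known reaction types are the acid-catalysed furanoside-to-pyranoside ring expansion of glycosides, the ring-size equilibration of cyclic ketals, and the dihydrofuro-to-pyrano rearrangement of hydroxyisopropyl dihydrofuroquinolones. The six-membered ring closes by 6-exo-trig attack of the tertiary oxygen on the C10=O(+) bond, the same bond completing a dioxolane ketal. No new stereocentre remains, because neither C–O bond at C2 or C3 is broken and both centres pass unchanged from 13 (C10 and C11 of 14 are transient). The step needs C-protonation of the enol ether to outrun ionisation of the tertiary alcohol (which, through an oxiranium ion, would lead into the enantiomeric series) and protonation of the two trisubstituted alkenes; the weak acid and the capped phenols should secure this. The equilibrium should favour 15 through relief of the strain of the dihydrofuran fused to the seven-membered ring and through the gem-dialkyl carbon becoming a ring member.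

**Step 11**
Reactants: 15 bis-silylated pyran
Product: 16 target, (2S,3S)-configured CNP0185870.1
Conditions: Bu4NF (2.5 equiv), AcOH (2.5 equiv), THF, 0 °C
Reagents that add atoms: none
Why: buffered fluoride cleavage of the two aryl silyl ethers; the enol ether, the alkenes and both stereocentres are inert to these conditions.

**Compound list**
1 | (2-bromo-4-methoxyphenyl)acetic acid | OC(=O)Cc1ccc(OC)cc1Br | starting material
2 | 3-methoxyphenol | COc1cccc(O)c1 | starting material
3 | [4-methoxy-2-(3-methoxyphenoxy)phenyl]acetic acid | OC(=O)Cc1ccc(OC)cc1Oc1cccc(OC)c1 | intermediate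
4 | 3,7-dimethoxydibenzo[b,f]oxepin-10(11H)-one | O=C1Cc2ccc(OC)cc2Oc2cc(OC)ccc12 | intermediate
5 | 2-bromo-3,7-dimethoxydibenzo[b,f]oxepin-10(11H)-one | O=C1Cc2cc(Br)c(OC)cc2Oc2cc(OC)ccc12 | intermediate
6 | 2-bromo-3,7-dihydroxydibenzo[b,f]oxepin-10(11H)-one | O=C1Cc2cc(Br)c(O)cc2Oc2cc(O)ccc12 | intermediate
7 | 3,7-dihydroxy-2-(3-methylbut-2-en-1-yl)dibenzo[b,f]oxepin-10(11H)-one | O=C1Cc2cc(CC=C(C)C)c(O)cc2Oc2cc(O)ccc12 | intermediate
8 | 2-(3-methylbut-2-en-1-yl)-3,7-bis(triisopropylsilyloxy)dibenzo[b,f]oxepin-10(11H)-one | O=C1Cc2cc(CC=C(C)C)c(O[Si](C(C)C)(C(C)C)C(C)C)cc2Oc2cc(O[Si](C(C)C)(C(C)C)C(C)C)ccc12 | intermediate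
9 | nerol, (Z)-3,7-dimethylocta-2,6-dien-1-ol | CC(C)=CCC/C(C)=C\CO | starting material
10 | [(2R,3S)-3-methyl-3-(4-methylpent-3-en-1-yl)oxiran-2-yl]methanol | OC[C@H]1O[C@@]1(C)CCC=C(C)C | intermediate
11 | (2S,3S)-3-(iodomethyl)-2-methyl-2-(4-methylpent-3-en-1-yl)oxirane | IC[C@H]1O[C@@]1(C)CCC=C(C)C | intermediate
12 | 11-{[(2R,3S)-3-methyl-3-(4-methylpent-3-en-1-yl)oxiran-2-yl]methyl} derivative of ketone 8 (C11 epimers) | O=C1c2ccc(O[Si](C(C)C)(C(C)C)C(C)C)cc2Oc2cc(O[Si](C(C)C)(C(C)C)C(C)C)c(CC=C(C)C)cc2C1C[C@H]1O[C@@]1(C)CCC=C(C)C | intermediate (not isolated)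
13 | dihydrofuran carbinol: (2S)-2-[(2S)-2-hydroxy-6-methylhept-5-en-2-yl]-2,3-dihydrofuran fused at C10–C11 (O on C10) of 2-prenyl-3,7-bis(triisopropylsilyloxy)dibenzo[b,f]oxepine | CC(C)=CCC[C@](C)(O)[C@@H]1CC2=C(O1)c1ccc(O[Si](C(C)C)(C(C)C)C(C)C)cc1Oc1cc(O[Si](C(C)C)(C(C)C)C(C)C)c(CC=C(C)C)cc12 | intermediate
14 | bicyclic ketal: 2,7-dioxabicyclo[2.2.1]heptane with C10 as ketal carbon (C11 epimers) | CC(C)=CCC[C@]1(C)O[C@@]2(O[C@H]1CC2c1cc(CC=C(C)C)c(O[Si](C(C)C)(C(C)C)C(C)C)cc1O3)c1ccc(O[Si](C(C)C)(C(C)C)C(C)C)cc13 | intermediate (not isolated)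
15 | bis(triisopropylsilyl) ether of the target, (2S,3S)-pyran | CC(C)=CCC[C@]1(C)OC2=C(C[C@@H]1O)c1cc(CC=C(C)C)c(O[Si](C(C)C)(C(C)C)C(C)C)cc1Oc1cc(O[Si](C(C)C)(C(C)C)C(C)C)ccc12 | intermediate
16 | CNP0185870.1, (2S,3S) | CC(C)=CCC[C@]1(C)OC2=C(C[C@@H]1O)c1cc(CC=C(C)C)c(O)cc1Oc1cc(O)ccc12 | target

Total step count: 11. Longest linear sequence: 9 steps (steps 1–6 and 9–11, from compound 1).

**Steps most likely to fail**

Step 10 (Proposed new method). The acid-mediated oxygen exchange may stall at the bicyclic ketal or settle at an equilibrium still rich in the five-membered isomer. Forcing it with stronger acid invites ionisation of the tertiary alcohol (erosion of enantiopurity through the oxiranium path) or hydration and cyclisation of the prenyl groups. The fallback uses known chemistry and gives up the ring-size change: direct acid-catalysed 6-endo opening of a trisubstituted epoxide at its tertiary carbon by the neighbouring ketone oxygen. Because this inverts the quaternary carbon and not the CH carbon, the enantiomeric epoxide is needed. It sets out from nerol 9 and ketone 8. Epoxidation of 9 with Ti(OiPr)4, L-(+)-diisopropyl tartrate and t-BuOOH gives the (2S,3R)-epoxy alcohol F1. PPh3, imidazole and I2 give the (2R,3R)-iodide F2. Alkylation of the potassium enolate of 8 (KN(SiMe3)2, THF, −78 to 0 °C) gives the epoxy ketone F3, which is isolated. Catalytic camphorsulfonic acid in CH2Cl2 at 0 °C should then close the pyran at the tertiary carbon with loss of H-11, coming back to the route at compound 15.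

Step 9. Carbon attack of the enolate on the epoxide (3-exo closure), over-alkylation at C11, or loss of the aryl silyl groups under the basic conditions may compete. The fallback removes the epoxide before the C–C bond is made and sets out from epoxy alcohol 10 and ketone 8. Payne rearrangement and hydroxide opening of 10 (aq NaOH, t-BuOH, 70 °C; net inversion at C2) give the (2S,3S)-triol F4. Selective iodination of the primary hydroxyl (PPh3, imidazole, I2) gives the iodo diol F5, and 2,2-dimethoxypropane with PPTS gives the acetonide iodide F6. Alkylation of the potassium enolate of 8 with F6 gives the acetonide ketone F7. Aqueous acetic acid frees the keto diol F8, which is cyclodehydrated under the PPTS conditions of step 10 (through 13), coming back to the route at compound 15.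

Step 5. Coupling through the γ-terminus of the allyl boronate (reverse-prenyl isomer), protodeboronation, or allylboration of the ketone may erode the prenylation. The fallback builds the prenyl group in two known operations from bromide 6. Stille coupling with allyltributylstannane (Pd(PPh3)4, LiCl, DMF, 90 °C), which has no regiochemical ambiguity, gives the 2-allyl ketone F9. Cross-metathesis with 2-methylbut-2-ene (second-generation Grubbs catalyst, CH2Cl2, 40 °C) then gives the prenyl group, coming back to the route at compound 7.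

**Further compounds**
F1 | step 10 | [(2S,3R)-3-methyl-3-(4-methylpent-3-en-1-yl)oxiran-2-yl]methanol | OC[C@@H]1O[C@]1(C)CCC=C(C)C
F2 | step 10 | (2R,3R)-3-(iodomethyl)-2-methyl-2-(4-methylpent-3-en-1-yl)oxirane | IC[C@@H]1O[C@]1(C)CCC=C(C)C
F3 | step 10 | 11-{[(2S,3R)-3-methyl-3-(4-methylpent-3-en-1-yl)oxiran-2-yl]methyl} derivative of ketone 8 (C11 epimers) | O=C1c2ccc(O[Si](C(C)C)(C(C)C)C(C)C)cc2Oc2cc(O[Si](C(C)C)(C(C)C)C(C)C)c(CC=C(C)C)cc2C1C[C@@H]1O[C@]1(C)CCC=C(C)C
F4 | step 9 | (2S,3S)-3,7-dimethyloct-6-ene-1,2,3-triol | OC[C@H](O)[C@@](C)(O)CCC=C(C)C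
F5 | step 9 | (2R,3S)-1-iodo-3,7-dimethyloct-6-ene-2,3-diol | IC[C@H](O)[C@@](C)(O)CCC=C(C)C
F6 | step 9 | (4R,5S)-4-(iodomethyl)-2,2,5-trimethyl-5-(4-methylpent-3-en-1-yl)-1,3-dioxolane | IC[C@@H]1OC(C)(C)O[C@@]1(C)CCC=C(C)C
F7 | step 9 | 11-{[(4S,5S)-2,2,5-trimethyl-5-(4-methylpent-3-en-1-yl)-1,3-dioxolan-4-yl]methyl} derivative of ketone 8 (C11 epimers) | O=C1c2ccc(O[Si](C(C)C)(C(C)C)C(C)C)cc2Oc2cc(O[Si](C(C)C)(C(C)C)C(C)C)c(CC=C(C)C)cc2C1C[C@@H]1OC(C)(C)O[C@@]1(C)CCC=C(C)C
F8 | step 9 | 11-[(2S,3S)-2,3-dihydroxy-3,7-dimethyloct-6-en-1-yl] derivative of ketone 8 (C11 epimers) | O=C1c2ccc(O[Si](C(C)C)(C(C)C)C(C)C)cc2Oc2cc(O[Si](C(C)C)(C(C)C)C(C)C)c(CC=C(C)C)cc2C1C[C@H](O)[C@@](C)(O)CCC=C(C)C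
F9 | step 5 | 2-allyl-3,7-dihydroxydibenzo[b,f]oxepin-10(11H)-one | O=C1Cc2cc(CC=C)c(O)cc2Oc2cc(O)ccc12
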